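**The levels.** The easy step is to average a flat row. In each earlier run below, X shows no trend from the first reading to the last.

| flask | Q | Z | G | remark | time |
|---|---|---|---|---|---|
| violet | 1 mM | 0.64 mM | 2 mM | run made earlier |  |
| red | 1 mM | 1.4 mM | 2 mM | run made earlier |  |
| teal | 1 mM | 2.9 mM | 2 mM | run made earlier |  |
| north-west | 1.0 mM | 1.20 mM | 2.00 mM |  | 3.0 min |
| south-east | 1.0 mM | 0.500 mM | 2.00 mM |  | 3.0 min |
| north | 1.0 mM | 4.00 mM | 2.00 mM |  | 3.0 min |

- violet (time / s: X / %): 25.0: 1.2; 50.0: 0.9; 80.0: 0.5; 90.0: 0.1; 120: 1.2
- red (time / s: X / %): 12.0: 6.4; 30.0: 6.5; 60.0: 5.2; 90.0: 6.0; 120: 6.4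
- teal (time / s: X / %): 25.0: 27.6; 50.0: 27.3; 80.0: 28.4; 90.0: 27.3; 120: 27.6

(scatter of a reading: 0.5 percentage points)

1. which of these holds the largest part of the Q at the end of north-west (J / E / Q / X)
2. which of these holds the largest part of the Q at the end of south-east (J / E / Q / X)
3. which of these holds the largest part of the Q at the end of north (J / E / Q / X)
4. final X in north-west, as a percentage of the Q charged

- the earlier runs were read with a standard deviation of 0.5 percentage points
- a reading or a percentage of G counts all its forms, free or not

So I take means as levels: violet 0.780 %, red 6.10 %, teal 27.6 %. I drop time from the reckoning, because the asked 3.0 min lies later than red's first flat reading at 12.0 s.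

**The curve.** Now I draw the level against charged [Z] on logarithmic axes. X carries 3 exchanged ligands, so I expect a steep start, with a slope towards 3. From violet to red the plateau order is 2.63: the rise of ln X per rise of ln charged [Z], an apparent reaction order. Each reading scatters by 0.5 percentage points, and violet's level is small, so this order is itself a reading. From red to teal the slope is 2.07, which is flatter. So the curve drawn through these readings has begun to bend by teal's 2.9 mM.

**My estimate.** North-west, at 1.20 mM, sits above violet and below red, on the steeper stretch. Going down from red, I multiply the level by 0.667. So I commit to 4.07 %.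

**The forecast.** It holds that “every run is already at equilibrium”. It names E for north-west, Q for south-east and X for north. Its final X in north-west is 4.6 %, higher than my figure.

**The flasks.** Among Q, E, J and X, the largest holders are E at 35.2 % in north-west, Q at 59.6 % in south-east and X at 40.8 % in north, as forecast. Final X in north-west is 3.59 %, below my figure and below the forecast's. J → D (k = 0.620 /s); L ⇌ G, rate k2*(cs2 - [G]) while solid is left; crystals form when [G] > cs2 (solubility = 0.500 mM, k = 13.0 /s); E + Z → G + J (k = 270 /M/s); J + Z → G + X (k = 190 /M/s); Q + Z → G + E (k = 280 /M/s)

**The order again.** North-west also holds D, at 37.0 % of the Q charged, which is more than its E. I now carry the plateau order 2.63 from that 3.59 % down to the 0.500 mM of south-east, which gives 0.359 %, and south-east stands at 0.335 %.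

Readings and results are calculated for an exercise; noise was put on by code.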